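The geranyl chain is disconnected between its benzylic carbon C1'' and vinylic carbon C2''. The key step exploits the free 5-OH of ring A and the adjacent C6. The array O5–C5–C6–C1'' is unmasked as an o-quinone methide whose oxygen binds an (E)-alkenylborate. The C9 alkenyl group then passes from boron to C1'' through a six-membered transition state, restoring the aromaticity of ring A and keeping the olefin geometry. The precursor is an achiral 5-hydroxychromone bearing a CH2–S+Me2 group at C6, placed there by a [2,3]-sigmatropic shift from the same oxygen. The C2 stereocentre is set last by asymmetric rhodium-catalysed conjugate arylation.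

Key step: step 5

Assumption: the rhodium/(S)-biaryl diphosphine catalyst is taken to deliver the aryl group to the same enone face of the chromone as it does with 2-cyclohexenone, which corresponds to (2S). If the sense proves opposite, the (R)-ligand is used. Flavanone locants are used throughout, and the geranyl carbons are C1'' (benzylic) to C8''.

Step 1
Reactants: 1 2',6'-dihydroxy-4'-methoxyacetophenone
Product: 3 5-hydroxy-7-methoxy-4H-chromen-4-one, via enaminone 2 (not isolated)
Conditions: Me2NCH(OMe)2, toluene, 100 °C; then conc. HCl, CH2Cl2, 40 °C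
Reagents that add atoms: N,N-dimethylformamide dimethyl acetal, COC(OC)N(C)C
Why: Enaminone condensation at the acetyl methyl group followed by acid-promoted addition–elimination ring closure (enaminone route to chromones) should give a single chromone, because the two hydroxyl groups of 1 are equivalent by symmetry and the one left over becomes the chelated 5-OH.

Step 2
Reactants: 3 5-hydroxy-7-methoxy-4H-chromen-4-one
Product: 5 5-hydroxy-7-methoxy-6-[(methylsulfanyl)methyl]-4H-chromen-4-one, via aryloxysulfonium chloride 4 (not isolated)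
Conditions: NCS, Me2S, CH2Cl2, −25 °C; add 3; then Et3N, −25 °C to rt
Reagents that add atoms: dimethyl sulfide, CSC
Why: In this Gassman-type ortho-alkylation of a phenol, O5 attacks the Corey–Kim sulfonium reagent, Et3N forms the ylide, and its [2,3]-sigmatropic shift can deliver CH2SMe only to C6, since the other ortho carbon C4a is quaternary and C8 is out of reach; tautomerisation then restores ring A.

Step 3
Reactants: 6 5-bromo-2-methylpent-2-ene; 7 lithium acetylide–ethylenediamine complex, LiC≡CH·H2NCH2CH2NH2
Product: 8 6-methylhept-5-en-1-yne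
Conditions: DMSO, 0 °C to rt
Reagents that add atoms: none
Why: SN2 alkylation of lithium acetylide by a primary bromide in a dipolar aprotic solvent is a standard terminal alkyne synthesis, and the trisubstituted alkene is inert to it.

Step 4
Reactants: 8 6-methylhept-5-en-1-yne
Product: 10 (1E)-1-iodo-2,6-dimethylhepta-1,5-diene, via alkenylalane 9 (not isolated)
Conditions: Me3Al, Cp2ZrCl2 (20 mol %), CH2Cl2, 0 °C to rt; then I2, THF, −30 °C
Reagents that add atoms: trimethylaluminium, C[Al](C)C; iodine, II
Why: Negishi zirconium-catalysed carboalumination adds methyl and aluminium syn across the terminal alkyne with aluminium at the terminus, and iodinolysis of the C–Al bond with retention should give the E-iodide while the isolated trisubstituted alkene stays untouched.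

Step 5
Reactants: 5 5-hydroxy-7-methoxy-6-[(methylsulfanyl)methyl]-4H-chromen-4-one; 10 (1E)-1-iodo-2,6-dimethylhepta-1,5-diene
Product: 14 6-[(2E)-3,7-dimethylocta-2,6-dien-1-yl]-5-hydroxy-7-methoxy-4H-chromen-4-one, via sulfonium triflate 11 (not isolated), via lithium alkenylborate 12 (not isolated), via boron-bound o-quinone methide 13 (not isolated)
Conditions: 5, MeOTf (1.0 equiv), CH2Cl2, 0 °C to rt; separately 10 (1.5 equiv), B(OiPr)3, n-BuLi, THF, −78 to 0 °C; slow addition of the first solution to the second, −40 °C to rt; aq. NH4Cl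
Reagents that add atoms: none
Why: S-Methylation turns the sulfide into a dimethylsulfonium leaving group; on mixing, the 5-OH protonates one isopropoxide of borate 12, the phenoxide binds boron, Me2S departs and the o-quinone methide (O5=C5–C6=C1'') arises already coordinated to the alkenylboronate as 13. The alkenyl group then migrates from boron to C1'' through a six-membered cyclic array (B–O5–C5–C6–C1''–C2''), and rearomatisation of ring A supplies the driving force. The closest known reaction types are the conjugate addition of alkenylboronates to o-quinone methides and the Petasis reaction of salicylaldehydes. No ring is closed and no stereocentre is formed; the E geometry of C2''=C3'' is carried over because boron-to-carbon transfer of an alkenyl group is stereoretentive. The step needs attack at C1'' in preference to C2 of the chromone, to self-dimerisation of the quinone methide and to [4+2] capture by the C6''=C7'' alkene; the tether through O5 can reach only C1'', and slow addition of 11 to an excess of 12 keeps the quinone methide dilute. The position on ring A (C6, not C8) is already fixed by the site of the sulfonium group.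

Step 6
Reactants: 14 6-[(2E)-3,7-dimethylocta-2,6-dien-1-yl]-5-hydroxy-7-methoxy-4H-chromen-4-one; 15 (3,4-dimethoxyphenyl)boronic acid
Product: 16 (2S)-2-(3,4-dimethoxyphenyl)-6-[(2E)-3,7-dimethylocta-2,6-dien-1-yl]-5-hydroxy-7-methoxy-2,3-dihydro-4H-chromen-4-one
Conditions: [Rh(OH)(cod)]2 (1.5 mol %), (S)-2,2'-bis[bis(3,4,5-trifluorophenyl)phosphino]-6,6'-dimethoxy-1,1'-biphenyl (3.3 mol %), 15 (3 equiv), CH2Cl2/H2O 10:1, 25 °C
Reagents that add atoms: none
Why: In this Hayashi–Miyaura asymmetric 1,4-addition, a reaction type established for 4-chromones with electron-poor biaryl diphosphines, the aryl-rhodium species should insert C2=C3 on the face left open by the (S)-ligand and so set (2S), and base-free hydrolysis of the rhodium enolate should release the flavanone without retro-oxa-Michael racemisation or attack on the unactivated geranyl alkenes.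

Compound list
1 | 2',6'-dihydroxy-4'-methoxyacetophenone | CC(=O)c1c(O)cc(OC)cc1O | starting material
2 | (E)-3-(dimethylamino)-1-(2,6-dihydroxy-4-methoxyphenyl)prop-2-en-1-one | CN(C)/C=C/C(=O)c1c(O)cc(OC)cc1O | intermediate
3 | 5-hydroxy-7-methoxy-4H-chromen-4-one | O=C1C=COc2cc(OC)cc(O)c12 | intermediate
4 | [(7-methoxy-4-oxo-4H-chromen-5-yl)oxy]dimethylsulfonium chloride | C[S+](C)Oc1cc(OC)cc2OC=CC(=O)c12.[Cl-] | intermediate
5 | 5-hydroxy-7-methoxy-6-[(methylsulfanyl)methyl]-4H-chromen-4-one | O=C1C=COc2cc(OC)c(CSC)c(O)c12 | intermediate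
6 | 5-bromo-2-methylpent-2-ene | BrCCC=C(C)C | starting material
7 | lithium acetylide–ethylenediamine complex | [Li+].[C-]#C.NCCN | starting material
8 | 6-methylhept-5-en-1-yne | C#CCCC=C(C)C | intermediate
9 | [(1E)-2,6-dimethylhepta-1,5-dien-1-yl]dimethylaluminium | C[Al](C)/C=C(\C)CCC=C(C)C | intermediate
10 | (1E)-1-iodo-2,6-dimethylhepta-1,5-diene | I/C=C(\C)CCC=C(C)C | intermediate
11 | [(5-hydroxy-7-methoxy-4-oxo-4H-chromen-6-yl)methyl]dimethylsulfonium triflate | O=C1C=COc2cc(OC)c(C[S+](C)C)c(O)c12.[O-]S(=O)(=O)C(F)(F)F | intermediate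
12 | lithium [(1E)-2,6-dimethylhepta-1,5-dien-1-yl]triisopropoxyborate | [Li+].CC(C)O[B-](OC(C)C)(OC(C)C)/C=C(\C)CCC=C(C)C | intermediate
13 | 7-methoxy-6-methylidenechromene-4,5-dione bound through O5 to the (E)-alkenyl diisopropyl boronate | COC1=CC2=C(C(=O)C=CO2)C(=[O+][B-](OC(C)C)(OC(C)C)/C=C(\C)CCC=C(C)C)C1=C | intermediate
14 | 6-[(2E)-3,7-dimethylocta-2,6-dien-1-yl]-5-hydroxy-7-methoxy-4H-chromen-4-one | O=C1C=COc2cc(OC)c(C/C=C(\C)CCC=C(C)C)c(O)c12 | intermediate
15 | (3,4-dimethoxyphenyl)boronic acid | COc1ccc(B(O)O)cc1OC | starting material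
16 | (2S)-2-(3,4-dimethoxyphenyl)-6-[(2E)-3,7-dimethylocta-2,6-dien-1-yl]-5-hydroxy-7-methoxy-2,3-dihydro-4H-chromen-4-one | COc1ccc([C@@H]2CC(=O)c3c(cc(OC)c(C/C=C(\C)CCC=C(C)C)c3O)O2)cc1OC | target

Total step count: 6. Longest linear sequence: 4 steps (1 → 3 → 5 → 14 → 16; the branch 6 → 8 → 10 → 14 → 16 is of equal length).

Steps most likely to fail

Step 5. Self-condensation of the quinone methide or its capture by isopropoxide may outrun the boron-to-carbon transfer, and methylation at the chromone carbonyl oxygen may compete with S-methylation during activation. The fallback sets out from 5 and 12 and replaces the quinone methide pathway by a metal-catalysed benzylic cross-coupling.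
- Acetylation of the 5-OH (Ac2O, pyridine) would give 7-methoxy-6-[(methylsulfanyl)methyl]-4-oxo-4H-chromen-5-yl acetate F1, which can no longer form a quinone methide.
- MeOTf would convert it into {[5-(acetyloxy)-7-methoxy-4-oxo-4H-chromen-6-yl]methyl}dimethylsulfonium triflate F2.
- PdCl2(dppf)-catalysed Suzuki–Miyaura-type coupling of this benzylic sulfonium salt with borate 12, by oxidative addition of zerovalent palladium into the benzylic C–S bond, would give 6-[(2E)-3,7-dimethylocta-2,6-dien-1-yl]-7-methoxy-4-oxo-4H-chromen-5-yl acetate F3.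
- Methanolysis (catalytic K2CO3, MeOH, 0 °C) comes back to the route at 14.

Step 2. O-Sulfonium formation at the strongly chelated 5-OH may be sluggish, so that ring chlorination by the reagent takes over. The fallback sets out from 3 and installs the one-carbon unit by halogenation and cross-coupling instead of a sigmatropic shift.
- Iodination with benzyltrimethylammonium dichloroiodate and CaCO3 in CH2Cl2/MeOH, which is directed to C6 in 5-hydroxy-7-alkoxy benzopyranones, would give 5-hydroxy-6-iodo-7-methoxy-4H-chromen-4-one F4.
- Stille coupling with Bu3SnCH2OH under Pd(PPh3)4 would give 5-hydroxy-6-(hydroxymethyl)-7-methoxy-4H-chromen-4-one F5.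
- Treatment of this activated benzylic alcohol with Me2S and TfOH in CH2Cl2 would give the sulfonium triflate, coming back to the route at 11.

Step 6. Sequestration of rhodium by the O5/O4 chelate, protodeboronation of the electron-rich boronic acid or poor facial selectivity may erode conversion and enantiopurity. The fallback sets out from 14 and 15 and obtains the stereocentre by kinetic resolution instead of enantioselective C–C bond formation.
- Conjugate arylation with Pd(OCOCF3)2 and 2,2'-bipyridine would give racemic 2-(3,4-dimethoxyphenyl)-6-[(2E)-3,7-dimethylocta-2,6-dien-1-yl]-5-hydroxy-7-methoxy-2,3-dihydro-4H-chromen-4-one F6.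
- Noyori asymmetric transfer hydrogenation with RuCl(p-cymene)[(R,R)-TsDPEN] in HCO2H/Et3N, run to about half conversion, should reduce the matched (2R)-ketone to (2R,4R)-2-(3,4-dimethoxyphenyl)-6-[(2E)-3,7-dimethylocta-2,6-dien-1-yl]-7-methoxy-3,4-dihydro-2H-chromene-4,5-diol F7.
- The unreacted (2S)-ketone is separated by chromatography, coming back to the route at 16.

Further compounds
F1 | step 5 | 7-methoxy-6-[(methylsulfanyl)methyl]-4-oxo-4H-chromen-5-yl acetate | O=C1C=COc2cc(OC)c(CSC)c(OC(C)=O)c12
F2 | step 5 | {[5-(acetyloxy)-7-methoxy-4-oxo-4H-chromen-6-yl]methyl}dimethylsulfonium triflate | O=C1C=COc2cc(OC)c(C[S+](C)C)c(OC(C)=O)c12.[O-]S(=O)(=O)C(F)(F)F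
F3 | step 5 | 6-[(2E)-3,7-dimethylocta-2,6-dien-1-yl]-7-methoxy-4-oxo-4H-chromen-5-yl acetate | O=C1C=COc2cc(OC)c(C/C=C(\C)CCC=C(C)C)c(OC(C)=O)c12
F4 | step 2 | 5-hydroxy-6-iodo-7-methoxy-4H-chromen-4-one | O=C1C=COc2cc(OC)c(I)c(O)c12
F5 | step 2 | 5-hydroxy-6-(hydroxymethyl)-7-methoxy-4H-chromen-4-one | O=C1C=COc2cc(OC)c(CO)c(O)c12
F6 | step 6 | racemic 2-(3,4-dimethoxyphenyl)-6-[(2E)-3,7-dimethylocta-2,6-dien-1-yl]-5-hydroxy-7-methoxy-2,3-dihydro-4H-chromen-4-one | COc1ccc(C2CC(=O)c3c(cc(OC)c(C/C=C(\C)CCC=C(C)C)c3O)O2)cc1OC
F7 | step 6 | (2R,4R)-2-(3,4-dimethoxyphenyl)-6-[(2E)-3,7-dimethylocta-2,6-dien-1-yl]-7-methoxy-3,4-dihydro-2H-chromene-4,5-diol | COc1ccc([C@H]2C[C@@H](O)c3c(cc(OC)c(C/C=C(\C)CCC=C(C)C)c3O)O2)cc1OC
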